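**Retrosynthetic overview**

1. The stereocentre is bought as (S)-2-methylbutanoic acid 1 and is never enolised on the way.
2. Aryl ester C–O: the central OH of the symmetric triol 2 is acylated with 1 (through its chloride 3) to give ester 4. Its two free ring positions are equivalent, so C-formylation to aldehyde 5 has one outcome.
3. Key disconnection, C(=O)–Cα of the enone: the formyl carbon of 5 reacts as an acyl anion (NHC Breslow intermediate) with an electrophilic styryl carbon. That carbon comes from boronic acid 6 and PhI(OAc)2 7 as iodonium salt 8, and the coupling gives target 9.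
4. No ring is formed; both benzene rings are bought.

Assumption: 5-methoxybenzene-1,2,3-triol (2) is taken as a purchasable catalogue phenol. Nothing here has been run; conditions are by analogy to known reaction types.

**Route**

Step 1
Reactants: 1 (S)-2-methylbutanoic acid; 2 5-methoxybenzene-1,2,3-triol
Product: 4 2,6-dihydroxy-4-methoxyphenyl (2S)-2-methylbutanoate, via (2S)-2-methylbutanoyl chloride 3 (not isolated)
Conditions: (a) 1, (COCl)2 (1.0 equiv), DMF (cat.), CH2Cl2, 0 °C → rt; (b) solution added to 2 (1.2 equiv), Et3N (1.2 equiv), THF, −78 → −30 °C, N2; cold 1 M HCl quench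
Reagents that add atoms: oxalyl chloride, O=C(Cl)C(=O)Cl (gives the Cl of 3; no atom of it stays in 4)
Why: Acid chloride formation without base, then O-acylation of a mono-phenoxide (Einhorn/Schotten–Baumann-type esterification): the central OH, flanked by two hydrogen-bond-donating OH groups, is the most acidic, so one equivalent of base makes its ammonium phenoxide, which is acylated at low temperature; no stereocentre is formed, and the (S) centre is kept because the amine is tied up as the phenoxide salt (no ketene) and the cold acid quench stops acyl migration.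

Step 2
Reactants: 4 2,6-dihydroxy-4-methoxyphenyl (2S)-2-methylbutanoate
Product: 5 3-formyl-2,6-dihydroxy-4-methoxyphenyl (2S)-2-methylbutanoate
Conditions: Cl2CHOMe (1.1 equiv), TiCl4 (2.5 equiv), CH2Cl2, −20 → 0 °C; then ice/1 M HCl
Reagents that add atoms: dichloromethyl methyl ether, COC(Cl)Cl (formyl carbon); water, O (formyl oxygen)
Why: Rieche formylation (electrophilic aromatic substitution directed ortho to a titanium phenoxide): the two free positions of 4 are equivalent and each is activated by ortho-OH, ortho-OMe and para-OH, so only one mono-aldehyde can form and the first formyl group deactivates the ring; the aryl ester and the stereocentre are inert to TiCl4 at or below 0 °C.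

Step 3
Reactants: 6 (E)-2-phenylethenylboronic acid; 7 (diacetoxyiodo)benzene
Product: 8 [(E)-2-phenylethenyl](phenyl)iodonium tetrafluoroborate
Conditions: BF3·OEt2 (1.1 equiv), CH2Cl2, 0 °C → rt; then sat. aq. NaBF4
Reagents that add atoms: sodium tetrafluoroborate, [Na+].F[B-](F)(F)F (counter-ion of 8)
Why: Boron-to-iodine(III) exchange of an alkenylboronic acid with BF3-activated PhI(OAc)2, a known stereoretentive alkenyl(aryl)iodonium synthesis, so the E double bond of 6 is carried into 8.

Step 4
Reactants: 5 3-formyl-2,6-dihydroxy-4-methoxyphenyl (2S)-2-methylbutanoate; 8 [(E)-2-phenylethenyl](phenyl)iodonium tetrafluoroborate (1.3 equiv)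
Product: 9 2,6-dihydroxy-4-methoxy-3-[(2E)-3-phenylprop-2-enoyl]phenyl (2S)-2-methylbutanoate
Conditions: 3-benzyl-5-(2-hydroxyethyl)-4-methylthiazolium chloride (15 mol %), TMEDA (1.5 equiv), toluene/CH2Cl2 4:1, −40 °C; pH 4 buffer work-up
Reagents that add atoms: none
Why: NHC-catalysed aldehyde C–H alkenylation with an alkenyl(aryl)iodonium salt, a known Breslow-intermediate reaction type pushed here to an unprotected, electron-rich salicylaldehyde: the carbene adds to the formyl group of 5 (activated by the internal O–H···O=C bond) to give the acyl anion equivalent, which is alkenylated at the iodine-bearing carbon of 8 with loss of PhI and retention of E geometry, joining two carbons that are both electrophilic in their reagents; no stereocentre is formed, and the ester α-CH is not deprotonated by TMEDA at −40 °C.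

**Compound list**

1 | (S)-2-methylbutanoic acid | CC[C@H](C)C(=O)O | starting material
2 | 5-methoxybenzene-1,2,3-triol | COc1cc(O)c(O)c(O)c1 | starting material
3 | (2S)-2-methylbutanoyl chloride | CC[C@H](C)C(Cl)=O | intermediate
4 | 2,6-dihydroxy-4-methoxyphenyl (2S)-2-methylbutanoate | CC[C@H](C)C(=O)Oc1c(O)cc(OC)cc1O | intermediate
5 | 3-formyl-2,6-dihydroxy-4-methoxyphenyl (2S)-2-methylbutanoate | CC[C@H](C)C(=O)Oc1c(O)cc(OC)c(C=O)c1O | intermediate
6 | (E)-2-phenylethenylboronic acid | OB(O)/C=C/c1ccccc1 | starting material
7 | (diacetoxyiodo)benzene | CC(=O)OI(OC(C)=O)c1ccccc1 | starting material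
8 | [(E)-2-phenylethenyl](phenyl)iodonium tetrafluoroborate | c1ccccc1/C=C/[I+]c1ccccc1.F[B-](F)(F)F | intermediate
9 | 2,6-dihydroxy-4-methoxy-3-[(2E)-3-phenylprop-2-enoyl]phenyl (2S)-2-methylbutanoate | CC[C@H](C)C(=O)Oc1c(O)cc(OC)c(C(=O)/C=C/c2ccccc2)c1O | target

**Step count**

Total steps: 4. Longest linear sequence: 3 (steps 1, 2, 4); step 3 is a one-step side branch.

**Steps most likely to fail, with fallbacks**

Step 4 is the most likely to fail. The aldehyde is electron-rich and has two ortho substituents, so Breslow-intermediate formation is slow, and phenoxide O-alkenylation or carbene attack on the aryl ester can compete. The fallback keeps the formyl carbon as the acyl nucleophile but makes it an acyl–rhodium hydride. Setting out from 5, phenol-directed Rh(I) hydroacylation of phenylacetylene ([Rh(cod)Cl]2 2.5 mol %, dppf 5 mol %, cat. Na2CO3, toluene, 60 °C) uses the 2-OH as the directing group. Syn addition across the alkyne gives the linear E-enone, which is 9 itself, where the fallback rejoins the route. Its own risk is linear versus branched regioselectivity with a terminal aryl alkyne. It makes no new compound (F0).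

Step 1 is the second risk. A terminal OH may be acylated instead of the central one, or the acyl group may migrate between neighbouring oxygens. The fallback sets out from 2. TBSCl (2.1 equiv), imidazole, DMF under equilibrating conditions gives the 1,3-disilyl ether 2,6-bis(tert-butyldimethylsilyloxy)-4-methoxyphenol F1, because the bulky groups avoid neighbouring oxygens. Its only free OH is acylated with 3 (pyridine, DMAP, CH2Cl2) to give 2,6-bis(tert-butyldimethylsilyloxy)-4-methoxyphenyl (2S)-2-methylbutanoate F2. HF·pyridine (THF, 0 °C) removes both silyl groups and gives 4, where the route is rejoined.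

Step 2 is the third risk. TiCl4 may cleave or shift the aryl ester, or the ring may be formylated twice. The fallback sets out from 4. NIS (1.0 equiv), MeCN, 0 °C gives 3-iodo-2,6-dihydroxy-4-methoxyphenyl (2S)-2-methylbutanoate F3. Pd-catalysed reductive carbonylation (Pd(OAc)2/PPh3, CO 1 atm, HCO2Na, DMF, 80 °C) then turns C–I into C–CHO under neutral conditions and gives 5, where the route is rejoined.

**Further compounds**

F0 | step 4 | none | none
F1 | step 1 | 2,6-bis(tert-butyldimethylsilyloxy)-4-methoxyphenol | COc1cc(O[Si](C)(C)C(C)(C)C)c(O)c(O[Si](C)(C)C(C)(C)C)c1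
F2 | step 1 | 2,6-bis(tert-butyldimethylsilyloxy)-4-methoxyphenyl (2S)-2-methylbutanoate | CC[C@H](C)C(=O)Oc1c(O[Si](C)(C)C(C)(C)C)cc(OC)cc1O[Si](C)(C)C(C)(C)C
F3 | step 2 | 3-iodo-2,6-dihydroxy-4-methoxyphenyl (2S)-2-methylbutanoate | CC[C@H](C)C(=O)Oc1c(O)cc(OC)c(I)c1O
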